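**Retrosynthetic overview**

Numbering used for all spiro compounds: ring A = C1–C5 (C1 methylidene carbon, C3 carbinol, C4 CHBr, C5 CMe2), C6 = spiro atom, ring B = C7–C11 (C8 ketone, C9 chloromethyl carbinol, C10 and C11 the adjacent methylenes).
Late stage: the C8 ketone comes from a cis C8,C9-diol, which comes from a C8=C9 alkene; the C3 alcohol comes from hydride reduction of a 4-bromo-3-ketone; the C1 methylidene comes from deconjugative protodesilylation of a 1-(silylmethyl)-1-en-3-one.
Key disconnection: ring B by a catalytic enantioselective Diels–Alder reaction that forms C10–C11 and C6–C7 together and sets the spiro center, from 3-methoxy-5,5-dimethyl-6-methylidenecyclohex-2-enone and 2-(chloromethyl)buta-1,3-diene.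
Enabling feature: C6 and C11 are the two carbons of an exocyclic C=CH2 on an α-methylene ketone of ring A (its C1 carbonyl is the later methylidene carbon), and C9 lies 1,4 to C6 in ring B, where a 2-substituted butadiene places its substituent, with C8 as the free internal diene carbon.
Ring order: ring A is taken from dimedone; ring B is closed in the key step; no other ring is formed.

Key step: step 7

Remark: the fixed numbering above is used instead of lowest-locant numbering, so an atom keeps its locant throughout. The catalyst antipode in step 7 is the one that leads to the (6S) adduct; this has the spatial arrangement of the (6R) center of the target, the descriptor changing only because the C1 substituent changes CIP priority.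

**Route**

Step 1
Reactants: 1 5,5-dimethylcyclohexane-1,3-dione (dimedone)
Product: 2 3-methoxy-5,5-dimethylcyclohex-2-en-1-one
Conditions: MeOH, TsOH·H2O (cat.), reflux, 3 Å molecular sieves
Reagents that add atoms: methanol, CO
Why: Acid-catalysed enol etherification of the symmetrical cyclic 1,3-dione gives a single vinylogous ester and creates no stereocenter.

Step 2
Reactants: 2 3-methoxy-5,5-dimethylcyclohex-2-en-1-one
Product: 3 6-[(dimethylamino)methyl]-3-methoxy-5,5-dimethylcyclohex-2-en-1-one (racemic)
Conditions: LiN(iPr)2, THF, −78 °C; then CH2=NMe2+ I− (Eschenmoser's salt), −78 → 0 °C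
Reagents that add atoms: dimethyl(methylidene)ammonium iodide, C=[N+](C)C.[I-]
Why: Kinetic deprotonation of a 3-alkoxyenone occurs at the α' carbon C6 (Stork–Danheiser regiochemistry) and the lithium enolate undergoes a Mannich reaction with the preformed iminium salt; the C6 stereocenter is racemic and disappears in step 3.

Step 3
Reactants: 3 6-[(dimethylamino)methyl]-3-methoxy-5,5-dimethylcyclohex-2-en-1-one
Product: 5 3-methoxy-5,5-dimethyl-6-methylidenecyclohex-2-en-1-one, via trimethylammonium iodide 4 (not isolated)
Conditions: MeI, CH2Cl2, rt; then K2CO3, CH2Cl2/H2O, rt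
Reagents that add atoms: none
Why: Exhaustive N-methylation followed by base-induced E1cB (Hofmann-type) elimination of trimethylamine from the β-ammonium ketone gives the α-methylene ketone, the exocyclic position being the only possible one because C5 is quaternary.

Step 4
Reactants: 6 3-methyl-2,5-dihydrothiophene 1,1-dioxide (3-methyl-3-sulfolene)
Product: 7 3-(bromomethyl)-2,5-dihydrothiophene 1,1-dioxide
Conditions: N-bromosuccinimide, (PhCO2)2 (cat.), PhCF3, reflux
Reagents that add atoms: N-bromosuccinimide, O=C1CCC(=O)N1Br
Why: Wohl–Ziegler radical bromination takes the methyl hydrogen atoms, since hydrogen abstraction at the ring methylenes next to the sulfone is polarity-mismatched for the bromine atom.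

Step 5
Reactants: 7 3-(bromomethyl)-2,5-dihydrothiophene 1,1-dioxide
Product: 8 3-(chloromethyl)-2,5-dihydrothiophene 1,1-dioxide
Conditions: LiCl (5 equiv), DMF, rt
Reagents that add atoms: lithium chloride, [Li+].[Cl-]
Why: Finkelstein-type SN2 halide exchange on the primary allylic bromide is driven to the chloride by excess chloride in a dipolar aprotic solvent.

Step 6
Reactants: 8 3-(chloromethyl)-2,5-dihydrothiophene 1,1-dioxide
Product: 9 2-(chloromethyl)buta-1,3-diene
Conditions: neat, BHT (trace), 130–150 °C, reduced pressure, distilled into a −78 °C trap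
Reagents that add atoms: none
Why: Thermal cheletropic extrusion of SO2 from the 3-sulfolene (retro-[4+1]) releases the 1,3-diene, which is removed by distillation as it forms to limit dimerisation.

Step 7
Reactants: 5 3-methoxy-5,5-dimethyl-6-methylidenecyclohex-2-en-1-one; 9 2-(chloromethyl)buta-1,3-diene
Product: 10 (6S)-9-(chloromethyl)-3-methoxy-5,5-dimethylspiro[5.5]undeca-2,8-dien-1-one
Conditions: chiral confined imidodiphosphorimidate Brønsted acid (IDPi, 3 mol %, antipode giving the 6S adduct), 9 (3 equiv), CH2Cl2, −40 → −20 °C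
Reagents that add atoms: none
Why: The catalyst protonates the carbonyl oxygen of 5 and holds the hydroxyallyl cation in its chiral anion pocket, and the exocyclic C6=CH2 then undergoes a concerted, asynchronous [4+2] cycloaddition with 9 in which the bond from the exocyclic CH2 (C11) to the diene terminus next to the chloromethyl-bearing carbon (C10) is the more advanced one and C6–C7 follows. The closest known reaction type is the Brønsted-acid-catalysed enantioselective spirocyclising Diels–Alder reaction of α-methylene cycloalkanones with 2-substituted butadienes, which gives chamigrene-type spiro[5.5]undecenes. Ring B is closed by this intermolecular [4π+2π] cycloaddition, both σ-bonds being formed suprafacially in the one step. The only new stereocenter, C6, is set by the catalyst, which shields one enantiotopic face of the exocyclic alkene; there is no endo/exo question because neither the dienophile CH2 nor the diene termini carry substituents. The step needs the "para" regiochemistry, secured by the match of the largest LUMO coefficient (the exocyclic CH2, β to the carbonyl) with the largest HOMO coefficient (C1 of the 2-substituted diene); it also needs site selectivity for the exocyclic over the ring C2=C3 alkene, secured because the latter is the donor-substituted alkene of the vinylogous ester, and it needs to outrun hetero-Diels–Alder dimerisation of 5, which excess diene and the flanking gem-dimethyl group should ensure.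

Step 8
Reactants: 10 (6S)-9-(chloromethyl)-3-methoxy-5,5-dimethylspiro[5.5]undeca-2,8-dien-1-one
Product: 12 (4R,6S)-4-bromo-9-(chloromethyl)-3-methoxy-5,5-dimethylspiro[5.5]undeca-2,8-dien-1-one, via silyl dienol ether 11 (not isolated)
Conditions: TMSOTf, Et3N, CH2Cl2, 0 °C; then N-bromosuccinimide, THF, −78 °C
Reagents that add atoms: N-bromosuccinimide, O=C1CCC(=O)N1Br
Why: Soft enolisation (O-silylation, then loss of the only enolisable hydrogen, at C4, since C6 is quaternary) gives the 1-silyloxy-3-methoxy-1,3-diene, which N-bromosuccinimide attacks at the diene terminus C4 as in the γ-halogenation of dienol ethers; the (4R) center is set by substrate control, bromine entering anti to the pseudoaxial C5 methyl group of the ring A half-chair that carries C7 pseudoaxial, a half-chair expected to be preferred because the sp2 carbon C8 turns no axial hydrogen toward ring A, so that Br ends cis to C7.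

Step 9
Reactants: 12 (4R,6S)-4-bromo-9-(chloromethyl)-3-methoxy-5,5-dimethylspiro[5.5]undeca-2,8-dien-1-one
Product: 13 (4R,6S,8R,9S)-4-bromo-9-(chloromethyl)-8,9-dihydroxy-3-methoxy-5,5-dimethylspiro[5.5]undec-2-en-1-one
Conditions: OsO4 (2 mol %), N-methylmorpholine N-oxide, acetone/H2O, 0 °C → rt
Reagents that add atoms: osmium tetroxide, O=[Os](=O)(=O)=O; N-methylmorpholine N-oxide, C[N+]1([O-])CCOCC1; water, O
Why: Upjohn dihydroxylation (concerted [3+2] syn addition) is chemoselective for the isolated trisubstituted alkene over the push-pull alkene of the vinylogous ester, and OsO4 should add to the ring B face anti to the pseudoaxial C1 carbon at the homoallylic spiro center (the bulkier C5 being pseudoequatorial), which places both new hydroxyl groups cis to C5 and sets C9 (S) and C8 (R).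

Step 10
Reactants: 13 (4R,6S,8R,9S)-4-bromo-9-(chloromethyl)-8,9-dihydroxy-3-methoxy-5,5-dimethylspiro[5.5]undec-2-en-1-one
Product: 15 (4R,6R,8R,9S)-4-bromo-9-(chloromethyl)-8,9-dihydroxy-5,5-dimethyl-1-[(trimethylsilyl)methyl]spiro[5.5]undec-1-en-3-one, via carbinol adduct 14 (not isolated)
Conditions: Me3SiCH2Li (4.5 equiv), CeCl3 (4.5 equiv), THF, −78 °C; then 0.5 M aq. HCl, THF, 0 °C
Reagents that add atoms: (trimethylsilyl)methyllithium, [Li]C[Si](C)(C)C; water, O
Why: The weakly basic organocerium reagent adds 1,2 to the hindered vinylogous-ester carbonyl (the two hydroxyl groups only consume reagent as alkoxides, and C4–H is not removed), and mild acid then effects the Stork–Danheiser transposition (allylic ionisation, hydration at the methoxy-bearing carbon, loss of methanol) to the 3-oxo-1-ene that retains the silylmethyl group; the C1 carbinol center of 14 is transient and no lasting stereocenter is formed.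

Step 11
Reactants: 15 (4R,6R,8R,9S)-4-bromo-9-(chloromethyl)-8,9-dihydroxy-5,5-dimethyl-1-[(trimethylsilyl)methyl]spiro[5.5]undec-1-en-3-one
Product: 16 (4R,6R,8R,9S)-4-bromo-9-(chloromethyl)-8,9-dihydroxy-5,5-dimethyl-1-methylidenespiro[5.5]undecan-3-one
Conditions: Bu4NF, AcOH (1:1.5), THF, −40 → 0 °C
Reagents that add atoms: none
Why: Fluoride cleaves the C–Si bond of the γ-silyl enone (a vinylogous α-silyl ketone) to the linear dienolate, and kinetic C-protonation of a dienolate by the acetic acid buffer occurs at the α-carbon C2, giving the deconjugated ketone with the exocyclic C1 methylidene (deconjugative protonation), while low temperature and buffering should prevent epimerisation at C4 and Favorskii-type bromide loss; no new stereocenter.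

Step 12
Reactants: 16 (4R,6R,8R,9S)-4-bromo-9-(chloromethyl)-8,9-dihydroxy-5,5-dimethyl-1-methylidenespiro[5.5]undecan-3-one
Product: 17 (3S,4R,6R,8R,9S)-4-bromo-9-(chloromethyl)-5,5-dimethyl-1-methylidenespiro[5.5]undecane-3,8,9-triol
Conditions: iBu2AlH (4 equiv), CH2Cl2, −78 °C; then aq. potassium sodium tartrate
Reagents that add atoms: none
Why: In the chair of ring A with equatorial bromine the axial C5 methyl group blocks axial attack on the C3 carbonyl, so the bulky aluminium hydride is delivered equatorially and gives the axial (3S) alcohol cis to bromine (substrate-controlled reduction of an α-bromo ketone), ring B being untouched.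

Step 13
Reactants: 17 (3S,4R,6R,8R,9S)-4-bromo-9-(chloromethyl)-5,5-dimethyl-1-methylidenespiro[5.5]undecane-3,8,9-triol
Product: 19 (3S,4R,6R,9S)-4-bromo-9-(chloromethyl)-3,9-dihydroxy-5,5-dimethyl-1-methylidenespiro[5.5]undecan-8-one, via dibutylstannylene acetal 18 (not isolated)
Conditions: Bu2SnO, MeOH, 65 °C; evaporate; then N-bromosuccinimide, CH2Cl2, 0 °C, dark
Reagents that add atoms: none
Why: The cis C8,C9 diol forms a five-membered dibutylstannylene acetal whose brominolysis oxidises the secondary C8–O–Sn carbon to the ketone (regioselective stannylene-mediated oxidation of vicinal diols), whereas the isolated C3 hydroxyl forms no stannylene and is left; the C8 stereocenter is erased and C3, C4, C6 and C9 are untouched.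

**Compound list**

1 | 5,5-dimethylcyclohexane-1,3-dione (dimedone) | CC1(C)CC(=O)CC(=O)C1 | starting material
2 | 3-methoxy-5,5-dimethylcyclohex-2-en-1-one | COC1=CC(=O)CC(C)(C)C1 | intermediate
3 | 6-[(dimethylamino)methyl]-3-methoxy-5,5-dimethylcyclohex-2-en-1-one (racemic) | COC1=CC(=O)C(CN(C)C)C(C)(C)C1 | intermediate
4 | [(4-methoxy-6,6-dimethyl-2-oxocyclohex-3-en-1-yl)methyl]trimethylammonium iodide (racemic) | COC1=CC(=O)C(C[N+](C)(C)C)C(C)(C)C1.[I-] | intermediate
5 | 3-methoxy-5,5-dimethyl-6-methylidenecyclohex-2-en-1-one | COC1=CC(=O)C(=C)C(C)(C)C1 | intermediate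
6 | 3-methyl-2,5-dihydrothiophene 1,1-dioxide | CC1=CCS(=O)(=O)C1 | starting material
7 | 3-(bromomethyl)-2,5-dihydrothiophene 1,1-dioxide | BrCC1=CCS(=O)(=O)C1 | intermediate
8 | 3-(chloromethyl)-2,5-dihydrothiophene 1,1-dioxide | ClCC1=CCS(=O)(=O)C1 | intermediate
9 | 2-(chloromethyl)buta-1,3-diene | C=CC(=C)CCl | intermediate
10 | (6S)-9-(chloromethyl)-3-methoxy-5,5-dimethylspiro[5.5]undeca-2,8-dien-1-one | O=C1C=C(OC)CC(C)(C)[C@@]12CCC(CCl)=CC2 | intermediate
11 | {[(6S)-9-(chloromethyl)-3-methoxy-5,5-dimethylspiro[5.5]undeca-1,3,8-trien-1-yl]oxy}trimethylsilane | C[Si](C)(C)OC1=CC(OC)=CC(C)(C)[C@@]12CCC(CCl)=CC2 | intermediate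
12 | (4R,6S)-4-bromo-9-(chloromethyl)-3-methoxy-5,5-dimethylspiro[5.5]undeca-2,8-dien-1-one (Br cis to C7 on ring A) | O=C1C=C(OC)[C@H](Br)C(C)(C)[C@@]12CCC(CCl)=CC2 | intermediate
13 | (4R,6S,8R,9S)-4-bromo-9-(chloromethyl)-8,9-dihydroxy-3-methoxy-5,5-dimethylspiro[5.5]undec-2-en-1-one (cis-diol, both OH cis to C5 on ring B) | O=C1C=C(OC)[C@H](Br)C(C)(C)[C@@]12CC[C@@](O)(CCl)[C@H](O)C2 | intermediate
14 | (4R,6S,8R,9S)-4-bromo-9-(chloromethyl)-3-methoxy-5,5-dimethyl-1-[(trimethylsilyl)methyl]spiro[5.5]undec-2-ene-1,8,9-triol (C1 epimers) | C[Si](C)(C)CC1(O)C=C(OC)[C@H](Br)C(C)(C)[C@@]12CC[C@@](O)(CCl)[C@H](O)C2 | intermediate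
15 | (4R,6R,8R,9S)-4-bromo-9-(chloromethyl)-8,9-dihydroxy-5,5-dimethyl-1-[(trimethylsilyl)methyl]spiro[5.5]undec-1-en-3-one | C[Si](C)(C)CC1=CC(=O)[C@H](Br)C(C)(C)[C@@]12CC[C@@](O)(CCl)[C@H](O)C2 | intermediate
16 | (4R,6R,8R,9S)-4-bromo-9-(chloromethyl)-8,9-dihydroxy-5,5-dimethyl-1-methylidenespiro[5.5]undecan-3-one | C=C1CC(=O)[C@H](Br)C(C)(C)[C@@]12CC[C@@](O)(CCl)[C@H](O)C2 | intermediate
17 | (3S,4R,6R,8R,9S)-4-bromo-9-(chloromethyl)-5,5-dimethyl-1-methylidenespiro[5.5]undecane-3,8,9-triol (3-OH cis to Br) | C=C1C[C@H](O)[C@H](Br)C(C)(C)[C@@]12CC[C@@](O)(CCl)[C@H](O)C2 | intermediate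
18 | 8,9-O-dibutylstannylene acetal of triol 17 | C=C1C[C@H](O)[C@H](Br)C(C)(C)[C@@]12CC[C@]3(CCl)O[Sn](CCCC)(CCCC)O[C@@H]3C2 | intermediate
19 | (3S,4R,6R,9S)-4-bromo-9-(chloromethyl)-3,9-dihydroxy-5,5-dimethyl-1-methylidenespiro[5.5]undecan-8-one | C=C1C[C@H](O)[C@H](Br)C(C)(C)[C@@]12CC[C@@](O)(CCl)C(=O)C2 | target

**Step count and risks**

Total step count: 13. Longest linear sequence: 10 steps (steps 1–3 and 7–13; the diene branch, steps 4–6 and 7–13, is equally long).

Steps most likely to fail:

1. Step 7. The cycloaddition may be sluggish, because a vinylogous-ester carbonyl activates the exocyclic alkene less than a plain ketone and the chloromethyl group lowers the nucleophilicity of the diene, or the enantioface discrimination may be insufficient. Fallback (sets out from 2, returns at 10): α'-alkylation of 2 (LiN(iPr)2; 4-iodo-2-{[(tert-butyldimethylsilyl)oxy]methyl}but-1-ene) would give 6-(3-{[(tert-butyldimethylsilyl)oxy]methyl}but-3-en-1-yl)-3-methoxy-5,5-dimethylcyclohex-2-en-1-one F1. O-acylation of its enolate with allyl chloroformate would give the allyl enol carbonate F2. Palladium-catalysed decarboxylative asymmetric allylic alkylation (Pd2(dba)3, t-Bu-PHOX ligand of the required handedness) would set the quaternary center in the (6S)-6-allyl ketone F3. Ring-closing metathesis (second-generation Grubbs catalyst, RuCl2(=CHPh)(H2IMes)(PCy3)) would close ring B at C8=C9 to the silyloxymethyl spirocycle F4. Desilylation (Bu4NF) would give the allylic alcohol F5, and MsCl/LiCl/2,6-lutidine would convert it into 10.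

2. Step 8. Facial selectivity of the C4 bromination may be poor, since the two ring B methylenes on C6 differ only at C8. Fallback (sets out from 12 as an epimer mixture, returns at 10): the C4 epimers are diastereomers and would be separated by chromatography; the unwanted (4S,6S)-4-bromo-9-(chloromethyl)-3-methoxy-5,5-dimethylspiro[5.5]undeca-2,8-dien-1-one F6 would be reduced back to 10 with Zn/AcOH (reductive removal of a vinylogous α-bromo carbonyl halogen) and resubmitted, so that separation and recycling replace kinetic face control.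

3. Step 11. The dienolate may epimerise at C4, lose bromide in a Favorskii-type process, or be protonated at the exocyclic carbon to give the conjugated 1-methyl enone. Fallback (sets out from 15, returns at 17): the ketone would be reduced first (iBu2AlH, CH2Cl2, −78 °C) to (3S,4R,6R,8R,9S)-4-bromo-9-(chloromethyl)-5,5-dimethyl-1-[(trimethylsilyl)methyl]spiro[5.5]undec-1-ene-3,8,9-triol F7. Its allylsilane would then be protodesilylated electrophilically (BF3·2AcOH, CH2Cl2, −20 °C), the proton adding at C2 and silicon leaving so that the alkene moves to the exocyclic position (SE2' substitution), to give 17.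

**Further compounds**

F1 | step 7 | 6-(3-{[(tert-butyldimethylsilyl)oxy]methyl}but-3-en-1-yl)-3-methoxy-5,5-dimethylcyclohex-2-en-1-one (racemic) | COC1=CC(=O)C(CCC(=C)CO[Si](C)(C)C(C)(C)C)C(C)(C)C1
F2 | step 7 | allyl 2-(3-{[(tert-butyldimethylsilyl)oxy]methyl}but-3-en-1-yl)-5-methoxy-3,3-dimethylcyclohexa-1,5-dien-1-yl carbonate | C=CCOC(=O)OC1=C(CCC(=C)CO[Si](C)(C)C(C)(C)C)C(C)(C)CC(OC)=C1
F3 | step 7 | (6S)-6-allyl-6-(3-{[(tert-butyldimethylsilyl)oxy]methyl}but-3-en-1-yl)-3-methoxy-5,5-dimethylcyclohex-2-en-1-one | O=C1C=C(OC)CC(C)(C)[C@@]1(CC=C)CCC(=C)CO[Si](C)(C)C(C)(C)C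
F4 | step 7 | (6S)-9-{[(tert-butyldimethylsilyl)oxy]methyl}-3-methoxy-5,5-dimethylspiro[5.5]undeca-2,8-dien-1-one | O=C1C=C(OC)CC(C)(C)[C@@]12CCC(CO[Si](C)(C)C(C)(C)C)=CC2
F5 | step 7 | (6S)-9-(hydroxymethyl)-3-methoxy-5,5-dimethylspiro[5.5]undeca-2,8-dien-1-one | O=C1C=C(OC)CC(C)(C)[C@@]12CCC(CO)=CC2
F6 | step 8 | (4S,6S)-4-bromo-9-(chloromethyl)-3-methoxy-5,5-dimethylspiro[5.5]undeca-2,8-dien-1-one | O=C1C=C(OC)[C@@H](Br)C(C)(C)[C@@]12CCC(CCl)=CC2
F7 | step 11 | (3S,4R,6R,8R,9S)-4-bromo-9-(chloromethyl)-5,5-dimethyl-1-[(trimethylsilyl)methyl]spiro[5.5]undec-1-ene-3,8,9-triol | C[Si](C)(C)CC1=C[C@H](O)[C@H](Br)C(C)(C)[C@@]12CC[C@@](O)(CCl)[C@H](O)C2
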